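**Assumption (one line):** the SMILES is read as an upper (2S,3S)-ent-epiafzelechin unit (U), a middle (2R,3R)-epiafzelechin unit (M) and a lower (2S,3S,4R)-flavan-3,4-diol unit (L), both 4→8 bonds 3,4-cis (all-cis pyrans in U and M), L 2,3-cis-3,4-trans; cat-A and cat-B are the antipodes of 3,3'-bis(2,4,6-triisopropylphenyl)-BINOL N-triflylphosphoramide, cat-A being whichever one gives the (2R,3R) ring (to be assigned once by a test reaction in step 5).

## Retrosynthetic overview

1. The all-cis 2-aryl-3-oxy-4-aryl pyrans of U and M are each the endo [4+2] adduct of an o-quinone methide (o-QM) with the (Z)-enol acetate 6. The cationic C4–C8 coupling most chemists would use gives 3,4-trans and is not used.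
2. The last ring-forming step is one double annulation on the middle chroman 11. The U pyran (diaryl o-QM) and the L pyran (methoxy-o-QM from a salicylaldehyde) close together under one catalyst, because U and L share the (2S,3S) sense.
3. The M pyran is made first, with the antipodal catalyst, from the symmetric diarylmethyl ether 4. Either ring of 4 gives the same o-QM, and the product 8 carries two differentiated CHO groups.
4. 4 comes from 2,4,6-trihydroxybenzaldehyde by dibenzylation, methylene dimerisation and DDQ/MeOH oxidation.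
5. Ring order: M, then U + L together. End game: deacetylation, debenzylation, and C4-OMe → C4-OH on L by SN1 anti to the 3-OH.

## Route

**Step 1**
Reactants: 1 2,4,6-trihydroxybenzaldehyde
Product: 2 2,4-bis(benzyloxy)-6-hydroxybenzaldehyde
Conditions: BnBr (2.1 equiv), K2CO3 (2.2 equiv), DMF, 0 °C → rt
Reagents that add atoms: benzyl bromide, BrCc1ccccc1
Why: Williamson etherification; the OH hydrogen-bonded to the CHO is the least nucleophilic and stays free.

**Step 2**
Reactants: 2 2,4-bis(benzyloxy)-6-hydroxybenzaldehyde (2 equiv)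
Product: 3 3,3'-methylenebis[4,6-bis(benzyloxy)-2-hydroxybenzaldehyde]
Conditions: (CH2O)n (0.5 equiv), MgCl2, Et3N, THF, reflux; 1 M HCl work-up
Reagents that add atoms: formaldehyde (as paraformaldehyde), C=O
Why: Magnesium-phenoxide (Casiraghi/Skattebøl-type) ortho-hydroxymethylation; with formaldehyde limiting, the salicyl alkoxide is captured by a second phenoxide at its only free ortho carbon to give the methylene-bridged bisphenol.

**Step 3**
Reactants: 3 3,3'-methylenebis[4,6-bis(benzyloxy)-2-hydroxybenzaldehyde]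
Product: 4 3,3'-(methoxymethylene)bis[4,6-bis(benzyloxy)-2-hydroxybenzaldehyde]
Conditions: DDQ (1.1 equiv), CH2Cl2/MeOH 4:1, 0 °C → rt
Reagents that add atoms: methanol, CO
Why: DDQ benzylic oxidation (hydride abstraction from the doubly activated diarylmethane) and capture of the cation/o-QM by methanol gives a storable o-QM precursor.

**Step 4**
Reactants: 5 1-(benzyloxy)-4-ethynylbenzene
Product: 6 (Z)-2-[4-(benzyloxy)phenyl]ethenyl acetate
Conditions: AcOH (1.5 equiv), [Ru(methallyl)2(dppb)] (2 mol %), toluene, 60 °C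
Reagents that add atoms: acetic acid, CC(O)=O
Why: Ru-catalysed anti-Markovnikov hydro-acyloxylation of a terminal alkyne via a vinylidene gives the (Z)-enol ester selectively.

**Step 5**
Reactants: 4 3,3'-(methoxymethylene)bis[4,6-bis(benzyloxy)-2-hydroxybenzaldehyde]; 6 (Z)-2-[4-(benzyloxy)phenyl]ethenyl acetate (3 equiv)
Product: 8 (2R,3R)-2,3-cis-3,4-cis-3-acetoxy-5,7-bis(benzyloxy)-2-[4-(benzyloxy)phenyl]-4-[4,6-bis(benzyloxy)-3-formyl-2-hydroxyphenyl]chromane-8-carbaldehyde, via o-quinone methide 7 (not isolated)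
Conditions: cat-A (10 mol %, antipode giving the (2R,3R) ring), 5 Å MS, CH2Cl2, −20 → 0 °C
Reagents that add atoms: none
Why: Proposed new method: the acid ionises the diarylmethyl ether to the ion-paired o-QM 7, which undergoes an inverse-demand hetero-Diels–Alder reaction with 6; the p-alkoxyphenyl group places the aryl at C2 and the acetoxy at C3, suprafacial addition of the Z-alkene sets 2,3-cis, the endo transition state sets 3,4-cis, and the chiral anion sets the (2R,3R) sense, while the aldehydes stay spectators without acetalisation (closest known: chiral N-triflylphosphoramide-catalysed [4+2] of o-QMs from o-hydroxybenzhydryl alcohols with styrenes).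

**Step 6**
Reactants: 8 middle-unit dialdehyde chroman; 9 3,5-bis(benzyloxy)phenol (3 equiv)
Product: 11 (2R,3R)-all-cis-3-acetoxy-5,7-bis(benzyloxy)-2-[4-(benzyloxy)phenyl]-4-[4,6-bis(benzyloxy)-3-formyl-2-hydroxyphenyl]-8-{[2,4-bis(benzyloxy)-6-hydroxyphenyl](hydroxy)methyl}chromane (carbinol epimers), via bromomagnesium phenoxide 10 (not isolated)
Conditions: 9, EtMgBr (3 equiv), Et2O, 0 °C; then toluene, 8, 20 °C; aq. NH4Cl
Reagents that add atoms: none
Why: Casiraghi ortho-specific hydroxyalkylation: the magnesium phenoxide delivers its ortho carbon to the non-chelated 8-CHO, while the salicylaldehyde CHO is deactivated as its magnesium chelate; the carbinol centre is lost again in step 7.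

**Step 7**
Reactants: 11 carbinol–salicylaldehyde chroman; 6 (Z)-2-[4-(benzyloxy)phenyl]ethenyl acetate (6 equiv)
Product: 13 3,3',3''-tri-O-acetyl-nona-O-benzyl-4-O-methyl (lower unit) derivative of the target, via bis(o-quinone methide) 12 (not isolated)
Conditions: cat-B (15 mol %, antipode giving the (2S,3S) U and L rings), HC(OMe)3 (3 equiv), CH2Cl2, −20 → 20 °C
Reagents that add atoms: trimethyl orthoformate, COC(OC)OC
Why: Proposed new method: in one flask the carbinol dehydrates to a diaryl o-QM and the salicylaldehyde, switched on as its dimethyl acetal, loses MeOH to a methoxy-o-QM (oxocarbenium), and each undergoes endo [4+2] with 6, so the U and L pyrans form together with five stereocentres (U all-cis, L 2,3-cis) in the (2S,3S) sense under one chiral anion; the L C4-OMe configuration is immaterial because it is reset in step 10 (closest known: acid-catalysed o-QM/styrene [4+2] and acid-promoted [4+2] of salicylaldehyde acetals with alkenes to 4-alkoxychromans).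

**Step 8**
Reactants: 13 tri-O-acetyl-nona-O-benzyl-4-O-methyl trimer
Product: 14 nona-O-benzyl-4-O-methyl (lower unit) trimer 3,3',3''-triol
Conditions: K2CO3 (0.5 equiv), MeOH/THF 1:1, 20–40 °C
Reagents that add atoms: none
Why: Zemplén-type transesterification removes the three secondary acetates; with all phenols benzylated there is no quinone-methide pathway for C2 epimerisation.

**Step 9**
Reactants: 14 nona-O-benzyl-4-O-methyl trimer triol
Product: 15 4-O-methyl ether (lower-unit C4) of the target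
Conditions: H2 (1 atm), 20% Pd(OH)2/C, EtOAc/MeOH 1:1, Et3N (trace), 20 °C
Reagents that add atoms: none
Why: Hydrogenolysis of the nine aryl benzyl ethers; the amine trace suppresses acid-promoted cleavage of the benzylic C4–OMe and of the interflavan bonds.

**Step 10**
Reactants: 15 4-O-methyl ether of the target
Product: 16 target (CNP0159291.1)
Conditions: H2O/MeCN 4:1, AcOH to pH ≈ 3, ≤ 1 mM, 20 °C; lyophilise
Reagents that add atoms: water, O
Why: SN1 solvolysis of the 5,7-dihydroxy-activated C4 ether under high dilution; water adds to the C4 cation anti to the axial 3-OH, giving the 2,3-cis-3,4-trans (4R) diol, under conditions too mild to ionise the C–C interflavan bonds.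

## Compound list

1 | 2,4,6-trihydroxybenzaldehyde | O=Cc1c(O)cc(O)cc1O | starting material
2 | 2,4-bis(benzyloxy)-6-hydroxybenzaldehyde | O=Cc1c(O)cc(OCc2ccccc2)cc1OCc1ccccc1 | intermediate
3 | 3,3'-methylenebis[4,6-bis(benzyloxy)-2-hydroxybenzaldehyde] | O=Cc1c(O)c(Cc2c(O)c(C=O)c(OCc3ccccc3)cc2OCc2ccccc2)c(OCc2ccccc2)cc1OCc1ccccc1 | intermediate
4 | 3,3'-(methoxymethylene)bis[4,6-bis(benzyloxy)-2-hydroxybenzaldehyde] | O=Cc1c(O)c(C(OC)c2c(O)c(C=O)c(OCc3ccccc3)cc2OCc2ccccc2)c(OCc2ccccc2)cc1OCc1ccccc1 | intermediate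
5 | 1-(benzyloxy)-4-ethynylbenzene | C#Cc1ccc(OCc2ccccc2)cc1 | starting material
6 | (Z)-2-[4-(benzyloxy)phenyl]ethenyl acetate | CC(=O)O/C=C\c1ccc(OCc2ccccc2)cc1 | intermediate
7 | o-quinone methide from 4 by loss of MeOH (aryl anti to the ring C=O) | O=CC1=C(OCc2ccccc2)C=C(OCc2ccccc2)/C(=C\c2c(O)c(C=O)c(OCc3ccccc3)cc2OCc2ccccc2)C1=O | intermediate
8 | (2R,3R)-all-cis-3-acetoxy-5,7-bis(benzyloxy)-2-[4-(benzyloxy)phenyl]-4-[4,6-bis(benzyloxy)-3-formyl-2-hydroxyphenyl]chromane-8-carbaldehyde | c9ccccc9COc1ccc([C@H]2Oc3c(c(OCc9ccccc9)cc(OCc9ccccc9)c3C=O)[C@@H](c3c(OCc9ccccc9)cc(OCc9ccccc9)c(C=O)c3O)[C@H]2OC(C)=O)cc1 | intermediate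
9 | 3,5-bis(benzyloxy)phenol | Oc1cc(OCc2ccccc2)cc(OCc2ccccc2)c1 | starting material
10 | bromomagnesium 3,5-bis(benzyloxy)phenoxide | Br[Mg]Oc1cc(OCc2ccccc2)cc(OCc2ccccc2)c1 | intermediate
11 | 8-{[2,4-bis(benzyloxy)-6-hydroxyphenyl](hydroxy)methyl} analogue of 8 with the 8-CHO converted (carbinol epimers; M unit 2R,3R all-cis) | c9ccccc9COc1ccc([C@H]2Oc3c(c(OCc9ccccc9)cc(OCc9ccccc9)c3C(O)c3c(OCc9ccccc9)cc(OCc9ccccc9)cc3O)[C@@H](c3c(OCc9ccccc9)cc(OCc9ccccc9)c(C=O)c3O)[C@H]2OC(C)=O)cc1 | intermediate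
12 | bis(o-quinone methide) from 11: diaryl o-QM on the future U ring and methoxy-o-QM on the future L ring | c9ccccc9COc1ccc([C@H]2Oc3c(c(OCc9ccccc9)cc(OCc9ccccc9)c3/C=C3\C(OCc9ccccc9)=CC(OCc9ccccc9)=CC3=O)[C@@H](C3=C(OCc9ccccc9)C=C(OCc9ccccc9)/C(=C\OC)C3=O)[C@H]2OC(C)=O)cc1 | intermediate
13 | tri-O-acetyl-nona-O-benzyl-4-O-methyl trimer (U 2S,3S all-cis; M 2R,3R all-cis; L 2S,3S with 4-OMe, 3,4-trans epimer drawn) | c9ccccc9COc1ccc([C@H]2Oc3c(c(OCc9ccccc9)cc(OCc9ccccc9)c3[C@H]3c4c(OCc9ccccc9)cc(OCc9ccccc9)cc4O[C@@H](c4ccc(OCc9ccccc9)cc4)[C@H]3OC(C)=O)[C@@H](c3c(OCc9ccccc9)cc(OCc9ccccc9)c4c3O[C@@H](c3ccc(OCc9ccccc9)cc3)[C@@H](OC(C)=O)[C@@H]4OC)[C@H]2OC(C)=O)cc1 | intermediate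
14 | nona-O-benzyl-4-O-methyl trimer 3,3',3''-triol | c9ccccc9COc1ccc([C@H]2Oc3c(c(OCc9ccccc9)cc(OCc9ccccc9)c3[C@H]3c4c(OCc9ccccc9)cc(OCc9ccccc9)cc4O[C@@H](c4ccc(OCc9ccccc9)cc4)[C@H]3O)[C@@H](c3c(OCc9ccccc9)cc(OCc9ccccc9)c4c3O[C@@H](c3ccc(OCc9ccccc9)cc3)[C@@H](O)[C@@H]4OC)[C@H]2O)cc1 | intermediate
15 | lower-unit 4-O-methyl ether of the target | Oc1ccc([C@H]2Oc3c(c(O)cc(O)c3[C@H]3c4c(O)cc(O)cc4O[C@@H](c4ccc(O)cc4)[C@H]3O)[C@@H](c3c(O)cc(O)c4c3O[C@@H](c3ccc(O)cc3)[C@@H](O)[C@@H]4OC)[C@H]2O)cc1 | intermediate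
16 | CNP0159291.1: ent-epiafzelechin-(4→8, 3,4-cis)-epiafzelechin-(4→8, 3,4-cis)-(2S,3S,4R)-4',5,7-trihydroxyflavan-3,4-diol | Oc1ccc([C@H]2Oc3c(c(O)cc(O)c3[C@H]3c4c(O)cc(O)cc4O[C@@H](c4ccc(O)cc4)[C@H]3O)[C@@H](c3c(O)cc(O)c4c3O[C@@H](c3ccc(O)cc3)[C@@H](O)[C@@H]4O)[C@H]2O)cc1 | target

## Summary

Total steps: 10. Longest linear sequence: 9 (1 → 2 → 3 → 4 → 8 → 11 → 13 → 14 → 15 → 16).

**Steps most likely to fail, with fallbacks**

- **Step 7 (double annulation).** The risk is that the electron-rich salicylaldehyde acetal does not engage the weak dienophile, or does so without catalyst control, and that the L-ring C4-OMe re-ionises. Fallback: from 11, NaBH4 (MeOH/THF, 0 °C) reduces only the salicylaldehyde to the salicyl alcohol F3. The double cycloaddition is then run on two carbinol-type o-QMs (cat-B, 6, no orthoformate) to give the protected trimer with an unsubstituted lower-unit C4, F4. DDQ in CH2Cl2/MeOH then methoxylates that CH2, the only unhindered benzylic position, trans to the 3-OAc, and the route is rejoined at 13.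
- **Step 5 (first asymmetric o-QM cycloaddition).** The risk is low reactivity of the enol acetate or poor enantiocontrol with the 5-alkoxy-flanked o-QM. Fallback: from 4 and 6, run the cycloaddition with achiral diphenyl phosphate to give the racemic all-cis chroman F1, then resolve it by preparative chromatography on a chiral stationary phase; the (2R,3R) antipode is 8.
- **Step 6 (magnesium-phenoxide addition in the presence of an acetate and a second CHO).** Fallback: from 9, ortho-iodination with NIS gives 3,5-bis(benzyloxy)-2-iodophenol F2. Nozaki–Hiyama–Kishi coupling of F2 (CrCl2, cat. NiCl2, DMF) with the non-chelated 8-CHO of 8 tolerates the ester and returns to 11.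

## Further compounds

F1 | step 5 | racemic all-cis 8 (1:1 mixture of 8 and its enantiomer) | c9ccccc9COc1ccc([C@H]2Oc3c(c(OCc9ccccc9)cc(OCc9ccccc9)c3C=O)[C@@H](c3c(OCc9ccccc9)cc(OCc9ccccc9)c(C=O)c3O)[C@H]2OC(C)=O)cc1.c9ccccc9COc1ccc([C@@H]2Oc3c(c(OCc9ccccc9)cc(OCc9ccccc9)c3C=O)[C@H](c3c(OCc9ccccc9)cc(OCc9ccccc9)c(C=O)c3O)[C@@H]2OC(C)=O)cc1
F2 | step 6 | 3,5-bis(benzyloxy)-2-iodophenol | Oc1cc(OCc2ccccc2)cc(OCc2ccccc2)c1I
F3 | step 7 | salicyl alcohol analogue of 11 (CHO reduced to CH2OH) | c9ccccc9COc1ccc([C@H]2Oc3c(c(OCc9ccccc9)cc(OCc9ccccc9)c3C(O)c3c(OCc9ccccc9)cc(OCc9ccccc9)cc3O)[C@@H](c3c(OCc9ccccc9)cc(OCc9ccccc9)c(CO)c3O)[C@H]2OC(C)=O)cc1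
F4 | step 7 | tri-O-acetyl-nona-O-benzyl trimer with lower-unit C4 = CH2 | c9ccccc9COc1ccc([C@H]2Oc3c(c(OCc9ccccc9)cc(OCc9ccccc9)c3[C@H]3c4c(OCc9ccccc9)cc(OCc9ccccc9)cc4O[C@@H](c4ccc(OCc9ccccc9)cc4)[C@H]3OC(C)=O)[C@@H](c3c(OCc9ccccc9)cc(OCc9ccccc9)c4c3O[C@@H](c3ccc(OCc9ccccc9)cc3)[C@@H](OC(C)=O)C4)[C@H]2OC(C)=O)cc1
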